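In a one-step world each starting material that leaves turns up as target, so one column of readings is the whole ledger. Thursday's flask is the one asked about, and Friday's ran at half its charge under the same gas. At 3.00 min they read 5.7% and 5.4%, so I take Friday's percentages for Thursday's flask.

| flask | starting material | gas phase | remark | time |
|---|---|---|---|---|
| Thursday's | 20 mM | 0.88 mM (held) | the very flask that is asked about, followed so far |  |
| Friday's | 10 mM | 0.88 mM (held) | run made earlier |  |
| flask | 20 mM | 0.88 mM (held) |  | 40 min |

| run | time / min | target / % |
|---|---|---|
| Thursday's | 0.500 | 0 |
| Thursday's | 1.00 | 0.2 |
| Thursday's | 1.33 | 0 |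
| Thursday's | 2.00 | 4.6 |
| Thursday's | 2.50 | 2.6 |
| Thursday's | 3.00 | 5.7 |
| Friday's | 3.00 | 5.4 |
| Friday's | 5.00 | 6.9 |
| Friday's | 8.00 | 13.5 |
| Friday's | 12.0 | 16.7 |
| Friday's | 15.0 | 16.5 |
| Friday's | 25.0 | 19.9 |
| Friday's | 40.0 | 18.4 |

(readings scatter by 1 percentage point)

- at the start none of the gas phase is in solution

- maple: doubling the saturation concentration of gas phase, all else as stated
- alder: doubling the transfer coefficient of the gas phase, all else as stated

1. how much target there is at 40 min, in percent of the starting material charged
2. the change that raises the amount of target at 40 min, in percent of the starting material charged most ("none" if none brings more than 2 percentage points) (maple / alder / none)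
3. amount of target at 40 min, in percent of the starting material charged, after maple

On that ledger, Friday's 13.5% at 8.00 min reads as a pseudo-first-order half-life of 38.2 min, a reading carrying the scatter of one point. Carried to 40 min, it lets 51.6% of the charge into target. Yet Friday's flask reads 19.9% at 25.0 min and 18.4% at 40.0 min, so the books do not close: 33 percentage points has gone somewhere unseen. Friday's flask keeps 35.7%: the kept share, target standing at a given time over what has entered target by then.

For Thursday's flask I commit to Friday's 18.4%. If entry follows c(dissolved gas), maple divides the half-life by 2, so 76.5% enters and the kept share leaves 27.3%. For alder I have no reckoning from these readings, so I name maple as the best change.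

The forecast gives 19%, maple and 32%, saying “I read this as an equilibrium”; its maple figure stands higher than mine.

The flask gives 17.4%. The best change is maple, which adds 5.3 points and reaches 22.7%, while alder adds 0.89 points.

    gas phase ⇌ dissolved gas, rate k1*(csat - [dissolved gas]) (kL = 0.0200 s⁻¹)
    starting material + dissolved gas → target (k = 0.580 M⁻¹ s⁻¹)
    starting material → side product (k = 2.50 × 10⁻⁴ s⁻¹)
    target ⇌ isomer of the product (K = 9.40, k = 9.00 × 10⁻⁴ s⁻¹)

By 40 min this flask has a net 46.7% of its charge through the reaction to target and 31.7% through the reaction to side product, more by the first, and at that time the first uses starting material 1.8 times as fast as the second. The kept share of that 46.7% is 16.7%, beside 17.4% of target and 29.2% of isomer of the product in the flask. In the neighbour flask with 80 mM of starting material, target and isomer of the product together hold 30.0%; the kept share of that is 10.7%, and that flask holds 12.3% of target.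

The numbers in the tables were computed for substances that don't exist; scatter was added.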